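**Plan**

1. Numbering: decalin C1–C10 (ring A = C1–C2–C3–C4–C5–C10, ring B = C5–C10), chain C11, C12, C13 (bears CH2OH), C14, C15, butenolide C16. The retrosynthesis cuts, in this order: the C16–O and C16–C(CH3) bonds of the butenolide, C12–C13, C9–C11, and C4–C5 of ring A together with a temporary C3 carbonyl.
2. Enabling feature: in ring A the quaternary gem-dimethyl carbon C4 lies between the unfunctionalised C3 and the ring-fusion carbon C5. C4 can therefore be inserted into the C3–C5 bond of an A-nor cyclopentene (C1–C2–C3–C5–C10) by a 1,2-shift of alkenyl C5 (C5=C6) from carbinol C3 to an exocyclic CMe2 centre, C3 becoming a ketone that is removed later.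
3. Forward: ring B is bought as 2-methylcyclohexane-1,3-dione; the five-membered A-nor ring is closed by a desymmetrising benzoin reaction and enlarged to ring A by the C4 insertion. The C3 carbonyl is then removed and C5=C6 hydrogenated; the C8 methyl and C9 enol triflate follow; the chain is joined at C9–C11, then C12–C13; the butenolide is closed last.
4. Stereochemistry: C10 from the chiral carbene catalyst; C5 from hydrogenation anti to the C10 methyl; C13=C14 (E) from a Z-selective bromo-ylide Wittig reaction followed by a stereoretentive Suzuki coupling; C15=C16 (Z) from anti addition of the carboxylate across the alkyne.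

Key step: step 6

Remark: in step 2 the enantiomer of the aminoindanol-derived triazolium salt is used that delivers (3aS,7aR)-4; its sense of induction is assumed, and the opposite enantiomer of the catalyst is used should it prove to be the other.

**Route**

Step 1
Reactants: 1 2-methylcyclohexane-1,3-dione; 2 acrolein
Product: 3 3-(1-methyl-2,6-dioxocyclohexyl)propanal
Conditions: H2O, rt
Reagents that add atoms: none
Why: Michael addition of the acidic C2–H of the 1,3-dione to the enal should give the prochiral quaternary carbon (future C10) carrying the C1–C2–C3 aldehyde arm.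

Step 2
Reactants: 3 3-(1-methyl-2,6-dioxocyclohexyl)propanal
Product: 4 (3aS,7aR)-7a-hydroxy-3a-methylhexahydro-1H-indene-1,4(2H)-dione
Conditions: chiral aminoindanol-derived N-pentafluorophenyl triazolium tetrafluoroborate (10 mol %), Et3N (10 mol %), toluene, rt
Reagents that add atoms: none
Why: Desymmetrising intramolecular crossed benzoin reaction: the carbene-bound acyl anion (C3) should add 5-exo to one of the two enantiotopic ring ketones under catalyst control, which fixes C10 and gives the cis-fused ketol.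

Step 3
Reactants: 4 (3aS,7aR)-7a-hydroxy-3a-methylhexahydro-1H-indene-1,4(2H)-dione
Product: 5 (S)-3a-methyl-3,3a,5,6-tetrahydro-1H-indene-1,4(2H)-dione
Conditions: methyl N-(triethylammoniosulfonyl)carbamate, toluene, 60 °C
Reagents that add atoms: none
Why: Syn elimination of the tertiary sulfamate ester can only take a hydrogen from C6 (C10 is quaternary, C3 is a carbonyl), so the conjugated C3(=O)–C5=C6 enone should form and the carbinol centre is erased.

Step 4
Reactants: 5 (S)-3a-methyl-3,3a,5,6-tetrahydro-1H-indene-1,4(2H)-dione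
Product: 6 (S)-3a'-methyl-3',3a',5',6'-tetrahydrospiro[[1,3]dioxolane-2,4'-inden]-1'(2'H)-one (C9 ethylene ketal of 5)
Conditions: ethylene glycol, p-TsOH·H2O (cat.), 4 Å MS, rt
Reagents that add atoms: ethylene glycol, OCCO
Why: Acid-catalysed ketalisation should take place at the saturated C9 ketone much faster than at the conjugated cyclopentenone carbonyl, as is general for bicyclic enediones of this kind.

Step 5
Reactants: 6 C9 ethylene ketal of the enedione
Product: 7 (3a'S)-3a'-methyl-1'-(prop-1-en-2-yl)-1',2',3',3a',5',6'-hexahydrospiro[[1,3]dioxolane-2,4'-inden]-1'-ol (carbinol epimers)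
Conditions: CeCl3 (anhydrous), isopropenylmagnesium bromide, THF, −78 °C; aq. NH4Cl
Reagents that add atoms: isopropenylmagnesium bromide, CC(=C)[Mg]Br
Why: The organocerium reagent should add 1,2 to the enone carbonyl without enolisation; the configuration of the new carbinol centre is of no consequence because C3 becomes sp2 in step 6.

Step 6
Reactants: 7 doubly allylic tertiary alcohol (dienyl carbinol)
Product: 8 (S)-5',5',8a'-trimethyl-3',5',8',8a'-tetrahydro-2'H-spiro[[1,3]dioxolane-2,1'-naphthalen]-6'(7'H)-one (4,4-dimethyl-Δ5-3-ketone, C9 ketal)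
Conditions: [N,N'-bis(3,5-di-tert-butylsalicylidene)-1,2-cyclohexanediamino]cobalt(II) (5 mol %), N-fluoro-2,4,6-trimethylpyridinium triflate (1.2 equiv), PhSiH3 (1.2 equiv), acetone, 0 °C → rt
Reagents that add atoms: none
Why: A cobalt(III) hydride, formed from the catalyst, the N-fluoropyridinium oxidant and the silane, should transfer a hydrogen atom to the CH2 terminus of the isopropenyl group, giving the tertiary radical at the future C4 next to carbinol C3; oxidation to the cation (radical–polar crossover), or 3-exo attack of the radical on C5 of the C5=C6 alkene, then shifts alkenyl C5 from C3 to C4 while C3–OH becomes the C3 ketone. The closest known reaction type is the hydrogen-atom-transfer-initiated semipinacol rearrangement of 1-(1-alkenyl)cycloalkanols, with the selenium-triggered ionic ring enlargement of ketones as its older counterpart. No bond to a new ring atom is made from outside: the cyclopentene ring C1–C2–C3–C5–C10 is enlarged to ring A by insertion of the exocyclic carbon C4 into the C3–C5 bond through a bridged, cyclopropylcarbinyl-type transition state. No new stereocentre arises, since C4 carries two methyl groups, C10 is a spectator and C5 stays sp2 until step 8. The step needs hydrogen-atom transfer at the isopropenyl group and not at the ring alkene, which the higher reactivity of the 1,1-disubstituted alkene should secure. It also needs migration of C5 and not of the C2 methylene, which the far higher migratory aptitude of an alkenyl carbon (and the radical pathway open only to it) should secure; the near-neutral conditions spare the dioxolane and avoid ionisation of the doubly allylic alcohol.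

Step 7
Reactants: 8 4,4-dimethyl-Δ5-3-ketone C9 ketal
Product: 10 (S)-5',5',8a'-trimethyl-3',5',6',7',8',8a'-hexahydro-2'H-spiro[[1,3]dioxolane-2,1'-naphthalene], via hydrazone 9 (not isolated)
Conditions: N2H4·H2O, KOH, diethylene glycol, 130 → 200 °C
Reagents that add atoms: none
Why: Wolff–Kishner reduction should remove the temporary C3 carbonyl; the quaternary C4 prevents migration of the C5=C6 alkene and the ketal is stable to base.

Step 8
Reactants: 10 Δ5-alkene C9 ketal
Product: 12 (4aS,8aS)-5,5,8a-trimethyloctahydronaphthalen-1(2H)-one, via saturated ketal 11 (not isolated)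
Conditions: H2 (5 atm), 10% Pd/C, EtOH–AcOH, rt; filter; then 2 M HCl, THF, rt
Reagents that add atoms: none
Why: Heterogeneous hydrogenation should deliver hydrogen to the α-face of C5=C6, anti to the angular C10 methyl and the axial C4 methyl, which sets C5 (trans ring fusion); acid then hydrolyses the dioxolane.

Step 9
Reactants: 12 (4aS,8aS)-5,5,8a-trimethyloctahydronaphthalen-1(2H)-one
Product: 13 (4aS,8aS)-2,5,5,8a-tetramethyloctahydronaphthalen-1(2H)-one (C2 epimers)
Conditions: LDA, THF, −78 °C; MeI, −78 → 0 °C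
Reagents that add atoms: iodomethane, CI
Why: Enolate alkylation can only take place at C8, the sole α-carbon with hydrogens; the epimer mixture is of no consequence because C8 becomes sp2 in step 10.

Step 10
Reactants: 13 (4aS,8aS)-2,5,5,8a-tetramethyloctahydronaphthalen-1(2H)-one
Product: 14 (4aS,8aS)-2,5,5,8a-tetramethyl-3,4,4a,5,6,7,8,8a-octahydronaphthalen-1-yl trifluoromethanesulfonate
Conditions: KHMDS, THF, −78 °C; PhNTf2, −78 → 0 °C
Reagents that add atoms: N-phenylbis(trifluoromethanesulfonimide), FC(F)(F)S(=O)(=O)N(c1ccccc1)S(=O)(=O)C(F)(F)F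
Why: Deprotonation at C8 gives the only possible, tetrasubstituted enolate, and O-triflation fixes the C8=C9 double bond, as known for 2,2,6-trialkylcyclohexanones.

Step 11
Reactants: 14 enol triflate
Product: 15 (4aS,8aS)-1-ethenyl-2,5,5,8a-tetramethyl-3,4,4a,5,6,7,8,8a-octahydronaphthalene
Conditions: tributyl(vinyl)stannane, Pd(PPh3)4 (5 mol %), LiCl, THF, 65 °C
Reagents that add atoms: tributyl(vinyl)stannane, C=C[Sn](CCCC)(CCCC)CCCC
Why: Stille coupling of hindered 2,6,6-trialkylcyclohexenyl triflates with vinylstannanes is well precedented and should install C11–C12 at C9.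

Step 12
Reactants: 16 (ethoxycarbonylmethylene)triphenylphosphorane; 17 3-(trimethylsilyl)prop-2-ynal
Product: 19 ethyl (Z)-2-bromo-5-(trimethylsilyl)pent-2-en-4-ynoate, via bromo ylide 18 (not isolated)
Conditions: NBS, CH2Cl2, −20 °C; then 17, K2CO3, −20 °C → rt
Reagents that add atoms: N-bromosuccinimide, O=C1CCC(=O)N1Br
Why: Bromination of the stabilised ylide followed by Wittig reaction should place the ester trans to the alkynyl group, as stabilised ylides do, which gives the (Z)-α-bromo enoate.

Step 13
Reactants: 15 vinyl diene; 19 ethyl (Z)-2-bromo-5-(trimethylsilyl)pent-2-en-4-ynoate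
Product: 21 ethyl (E)-2-{2-[(4aS,8aS)-2,5,5,8a-tetramethyl-3,4,4a,5,6,7,8,8a-octahydronaphthalen-1-yl]ethyl}-5-(trimethylsilyl)pent-2-en-4-ynoate, via alkylborane 20 (not isolated)
Conditions: 9-BBN, THF, 0 °C → rt; then 19, PdCl2(dppf) (5 mol %), AsPh3, aq. K3PO4, DMF, rt
Reagents that add atoms: none
Why: 9-BBN should hydroborate only the monosubstituted vinyl terminus (the tetrasubstituted ring alkene is inert), and the B-alkyl Suzuki–Miyaura coupling should replace bromine with retention, so that the chain ends up cis to the alkynyl group (E-enoate).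

Step 14
Reactants: 21 silyl enynoate
Product: 23 (E)-2-{2-[(4aS,8aS)-2,5,5,8a-tetramethyl-3,4,4a,5,6,7,8,8a-octahydronaphthalen-1-yl]ethyl}pent-2-en-4-yn-1-ol, via silyl enynol 22 (not isolated)
Conditions: DIBAL-H, CH2Cl2, −78 °C; then MeOH, K2CO3, rt
Reagents that add atoms: none
Why: DIBAL-H should reduce the conjugated ester 1,2 to the allylic alcohol, and methanolysis under mild base removes the alkynyl silyl group without touching the alkene geometry.

Step 15
Reactants: 24 but-2-ynoic acid
Product: 25 (Z)-3-iodobut-2-enoic acid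
Conditions: NaI, AcOH, 115 °C
Reagents that add atoms: sodium iodide, [Na+].[I-]
Why: Conjugate addition of iodide and anti protonation (net anti hydroiodination of the ynoic acid) should give the Z isomer with iodine cis to the carboxyl group.

Step 16
Reactants: 23 terminal enynol; 25 (Z)-3-iodobut-2-enoic acid
Product: 27 (Z)-5-{(E)-3-(hydroxymethyl)-5-[(4aS,8aS)-2,5,5,8a-tetramethyl-3,4,4a,5,6,7,8,8a-octahydronaphthalen-1-yl]pent-2-en-1-ylidene}-4-methylfuran-2(5H)-one, via enynoic acid 26 (not isolated)
Conditions: Pd(PPh3)4 (5 mol %), CuI (10 mol %), Et3N, MeCN, rt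
Reagents that add atoms: none
Why: Sonogashira coupling followed in the same flask by metal-promoted 5-exo-dig anti addition of the cis carboxylate to the alkyne should give the (Z)-γ-ylidene butenolide; the E geometry of the enynol keeps the free hydroxyl away from the alkyne.

**Compound list**

1 | 2-methylcyclohexane-1,3-dione | CC1C(=O)CCCC1=O | starting material
2 | acrolein | C=CC=O | starting material
3 | 3-(1-methyl-2,6-dioxocyclohexyl)propanal | CC1(CCC=O)C(=O)CCCC1=O | intermediate
4 | (3aS,7aR)-7a-hydroxy-3a-methylhexahydro-1H-indene-1,4(2H)-dione | C[C@]12CCC(=O)[C@@]1(O)CCCC2=O | intermediate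
5 | (S)-3a-methyl-3,3a,5,6-tetrahydro-1H-indene-1,4(2H)-dione | C[C@]12CCC(=O)C1=CCCC2=O | intermediate
6 | (S)-3a'-methyl-3',3a',5',6'-tetrahydrospiro[[1,3]dioxolane-2,4'-inden]-1'(2'H)-one | C[C@]12CCC(=O)C1=CCCC23OCCO3 | intermediate
7 | (3a'S)-3a'-methyl-1'-(prop-1-en-2-yl)-1',2',3',3a',5',6'-hexahydrospiro[[1,3]dioxolane-2,4'-inden]-1'-ol (carbinol epimers) | C[C@]12CCC(O)(C(C)=C)C1=CCCC23OCCO3 | intermediate
8 | (S)-5',5',8a'-trimethyl-3',5',8',8a'-tetrahydro-2'H-spiro[[1,3]dioxolane-2,1'-naphthalen]-6'(7'H)-one | C[C@]12CCC(=O)C(C)(C)C1=CCCC23OCCO3 | intermediate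
9 | hydrazone of 8 | C[C@]12CCC(=NN)C(C)(C)C1=CCCC23OCCO3 | intermediate
10 | (S)-5',5',8a'-trimethyl-3',5',6',7',8',8a'-hexahydro-2'H-spiro[[1,3]dioxolane-2,1'-naphthalene] | C[C@]12CCCC(C)(C)C1=CCCC23OCCO3 | intermediate
11 | (4a'S,8a'S)-5',5',8a'-trimethyloctahydro-2'H-spiro[[1,3]dioxolane-2,1'-naphthalene] | C[C@]12CCCC(C)(C)[C@@H]1CCCC23OCCO3 | intermediate
12 | (4aS,8aS)-5,5,8a-trimethyloctahydronaphthalen-1(2H)-one | C[C@]12CCCC(C)(C)[C@@H]1CCCC2=O | intermediate
13 | (4aS,8aS)-2,5,5,8a-tetramethyloctahydronaphthalen-1(2H)-one (C2 epimers) | C[C@]12CCCC(C)(C)[C@@H]1CCC(C)C2=O | intermediate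
14 | (4aS,8aS)-2,5,5,8a-tetramethyl-3,4,4a,5,6,7,8,8a-octahydronaphthalen-1-yl trifluoromethanesulfonate | C[C@]12CCCC(C)(C)[C@@H]1CCC(C)=C2OS(=O)(=O)C(F)(F)F | intermediate
15 | (4aS,8aS)-1-ethenyl-2,5,5,8a-tetramethyl-3,4,4a,5,6,7,8,8a-octahydronaphthalene | C[C@]12CCCC(C)(C)[C@@H]1CCC(C)=C2C=C | intermediate
16 | (ethoxycarbonylmethylene)triphenylphosphorane | CCOC(=O)C=P(c1ccccc1)(c1ccccc1)c1ccccc1 | starting material
17 | 3-(trimethylsilyl)prop-2-ynal | C[Si](C)(C)C#CC=O | starting material
18 | ethyl bromo(triphenyl-λ5-phosphanylidene)acetate | CCOC(=O)C(Br)=P(c1ccccc1)(c1ccccc1)c1ccccc1 | intermediate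
19 | ethyl (Z)-2-bromo-5-(trimethylsilyl)pent-2-en-4-ynoate | CCOC(=O)/C(Br)=C/C#C[Si](C)(C)C | intermediate
20 | 9-{2-[(4aS,8aS)-2,5,5,8a-tetramethyl-3,4,4a,5,6,7,8,8a-octahydronaphthalen-1-yl]ethyl}-9-borabicyclo[3.3.1]nonane | C1CC2CCCC(C1)B2CCC1=C(C)CC[C@H]2C(C)(C)CCC[C@]12C | intermediate
21 | ethyl (E)-2-{2-[(4aS,8aS)-2,5,5,8a-tetramethyl-3,4,4a,5,6,7,8,8a-octahydronaphthalen-1-yl]ethyl}-5-(trimethylsilyl)pent-2-en-4-ynoate | CCOC(=O)/C(CCC1=C(C)CC[C@H]2C(C)(C)CCC[C@]12C)=C/C#C[Si](C)(C)C | intermediate
22 | (E)-2-{2-[(4aS,8aS)-2,5,5,8a-tetramethyl-3,4,4a,5,6,7,8,8a-octahydronaphthalen-1-yl]ethyl}-5-(trimethylsilyl)pent-2-en-4-yn-1-ol | OC/C(CCC1=C(C)CC[C@H]2C(C)(C)CCC[C@]12C)=C/C#C[Si](C)(C)C | intermediate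
23 | (E)-2-{2-[(4aS,8aS)-2,5,5,8a-tetramethyl-3,4,4a,5,6,7,8,8a-octahydronaphthalen-1-yl]ethyl}pent-2-en-4-yn-1-ol | OC/C(CCC1=C(C)CC[C@H]2C(C)(C)CCC[C@]12C)=C/C#C | intermediate
24 | but-2-ynoic acid | CC#CC(=O)O | starting material
25 | (Z)-3-iodobut-2-enoic acid | C/C(I)=C/C(=O)O | intermediate
26 | (2Z,6E)-7-(hydroxymethyl)-3-methyl-9-[(4aS,8aS)-2,5,5,8a-tetramethyl-3,4,4a,5,6,7,8,8a-octahydronaphthalen-1-yl]nona-2,6-dien-4-ynoic acid | OC(=O)/C=C(/C)C#C/C=C(/CO)CCC1=C(C)CC[C@H]2C(C)(C)CCC[C@]12C | intermediate
27 | (Z)-5-{(E)-3-(hydroxymethyl)-5-[(4aS,8aS)-2,5,5,8a-tetramethyl-3,4,4a,5,6,7,8,8a-octahydronaphthalen-1-yl]pent-2-en-1-ylidene}-4-methylfuran-2(5H)-one | CC1=CC(=O)O/C1=C\C=C(\CO)CCC1=C(C)CC[C@H]2C(C)(C)CCC[C@]12C | target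

**Step count**

Total: 16 steps. Longest linear sequence: 14 steps (steps 1–11, 13, 14 and 16); steps 12 and 15 are side branches.

**Steps most likely to fail**

Step 6. Hydrogen-atom transfer could take place at the ring alkene instead of the isopropenyl group, or the C4 cation could be trapped by the neighbouring hydroxyl or lose a proton before the shift. The fallback is the ionic, selenium-triggered ring enlargement. Setting out from 6, 2-lithio-2-(methylseleno)propane (from 2,2-bis(methylseleno)propane and n-BuLi, THF, −78 °C) should add 1,2 to the enone carbonyl to give the β-hydroxyalkyl selenide F1. Silver tetrafluoroborate on basic alumina in CH2Cl2 (0 °C → rt) then turns selenium into the leaving group at C4, and the same shift of alkenyl C5 gives 8, where the route is rejoined.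

Step 13. The alkylborane could undergo protodeboronation or β-hydride elimination, and the aqueous base could cleave the alkynyl silane or add to the bromo enynoate, with loss of material or of alkene geometry. The fallback builds the trisubstituted alkene by a Wittig reaction instead. Setting out from 20, oxidation (NaOH, H2O2) gives the homoallylic alcohol F2, and iodine, PPh3 and imidazole convert it into the iodide F3. Alkylation of ylide 16 with F3 (MeCN, reflux) gives the phosphonium iodide F4, and aqueous NaOH gives the α-substituted stabilised ylide F5. Its E-selective Wittig reaction with aldehyde 17 (CH2Cl2, rt) returns to the route at 21.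

Step 16. Cyclisation could take the 6-endo course to a pyranone, the alkyne could homocouple, or the free hydroxyl could interfere with the metals. The fallback separates coupling and ring closure. Setting out from 23, Sonogashira coupling with ethyl (Z)-3-iodobut-2-enoate (PdCl2(PPh3)2, CuI, Et3N, THF) gives the dienynoic ester F6. LiOH (THF–H2O) liberates acid 26, which is isolated this time and closed in a separate silver(I)-catalysed 5-exo-dig cycloisomerisation (AgNO3 cat., acetone, rt), rejoining the route at 27.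

Further compounds
F1 | step 6 | (3a'S)-3a'-methyl-1'-[2-(methylselanyl)propan-2-yl]-1',2',3',3a',5',6'-hexahydrospiro[[1,3]dioxolane-2,4'-inden]-1'-ol | C[C@]12CCC(O)(C(C)(C)[Se]C)C1=CCCC23OCCO3
F2 | step 13 | 2-[(4aS,8aS)-2,5,5,8a-tetramethyl-3,4,4a,5,6,7,8,8a-octahydronaphthalen-1-yl]ethanol | OCCC1=C(C)CC[C@H]2C(C)(C)CCC[C@]12C
F3 | step 13 | (4aS,8aS)-1-(2-iodoethyl)-2,5,5,8a-tetramethyl-3,4,4a,5,6,7,8,8a-octahydronaphthalene | ICCC1=C(C)CC[C@H]2C(C)(C)CCC[C@]12C
F4 | step 13 | {1-ethoxy-1-oxo-4-[(4aS,8aS)-2,5,5,8a-tetramethyl-3,4,4a,5,6,7,8,8a-octahydronaphthalen-1-yl]butan-2-yl}triphenylphosphonium iodide | CCOC(=O)C(CCC1=C(C)CC[C@H]2C(C)(C)CCC[C@]12C)[P+](c1ccccc1)(c1ccccc1)c1ccccc1.[I-]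
F5 | step 13 | ethyl 4-[(4aS,8aS)-2,5,5,8a-tetramethyl-3,4,4a,5,6,7,8,8a-octahydronaphthalen-1-yl]-2-(triphenyl-λ5-phosphanylidene)butanoate | CCOC(=O)C(CCC1=C(C)CC[C@H]2C(C)(C)CCC[C@]12C)=P(c1ccccc1)(c1ccccc1)c1ccccc1
F6 | step 16 | ethyl (2Z,6E)-7-(hydroxymethyl)-3-methyl-9-[(4aS,8aS)-2,5,5,8a-tetramethyl-3,4,4a,5,6,7,8,8a-octahydronaphthalen-1-yl]nona-2,6-dien-4-ynoate | CCOC(=O)/C=C(/C)C#C/C=C(/CO)CCC1=C(C)CC[C@H]2C(C)(C)CCC[C@]12C
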